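all flasks: starting material 0.18 M (fed, over 20 h)
- eta: reagent 0.072 M; run made earlier; the fed solution adds 0.20 times the starting volume
- beta: reagent 0.11 M; run made earlier; the fed solution adds 0.20 times the starting volume
- flask: reagent 0.144 M; the fed solution adds 0.20 times the starting volume; time 6.0 d

| run | time / d | starting material / % | single product / % |
|---|---|---|---|
| eta | 0.417 | 28 | 9 |
| eta | 1.25 | 67 | 9 |
| eta | 2.00 | 52 | 7 |
| eta | 3.00 | 44 | 8 |
| eta | 5.00 | 35 | 6 |
| beta | 0.417 | 23 | 7 |
| beta | 1.25 | 62 | 11 |
| beta | 2.00 | 51 | 7 |
| beta | 3.00 | 45 | 3 |
| beta | 5.00 | 33 | 8 |

(scatter of a reading: 1.5 percentage points)

- charges are per starting volume, the dose included; the dosed solution carries all of it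
- percentages count the whole charge, also what has not yet gone in

- starting material at 6.0 d, in percent of the starting material charged
- single product at 6.0 d, in percent of the starting material charged
- bis adduct at 6.0 d, in percent of the starting material charged
- tris adduct at 6.0 d, in percent of the starting material charged

**Filling number.** The eta run holds less single product than random placing of reagent gives, and that comparison gives me my scale. Each starting material offers 3 places, so I define the filling number, the reagent charged over the places offered, [reagent]/(3[starting material]). For the eta run it is 13.3%. Random filling would then leave 30.0% as single product, but 8% is read at 3.00 d. So I read the statistical case as the zero and expect reagent to favour molecules already begun, which brings the tris adduct share towards the filling number.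

**Reading it off.** For the flask the number is 26.7%. I assume all reagent ends bound, so tris adduct = filling number − single product/3 − 2 bis adduct/3. Late single product averages 6.50% in the readings of both runs. Taking that reading for the single product of the flask, and bis adduct between zero and that reading, I commit to tris adduct between 20.2% and 24.5%.

**Second number.** One number does not carry starting material. From 2.00 d to 5.00 d it falls 17 percentage points in eta and 18 points in beta, although their filling numbers are 13.3% and 20.4%. I expect some path without reagent, and a flask reading below 33%.

**The forecast.** The forecast gives 29%, 7%, 42% and 22% for starting material, single product, bis adduct and tris adduct, and differs from my reckoning on bis adduct: “That split is poorly determined, so I guess bis is larger”.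

**The result.** The flask gives 27.6% starting material, 7.60% single product, 4.18% bis adduct and 21.3% tris adduct.

    2 starting material → self-condensation product (k = 0.0550 /M/h)
    reagent + single product → bis adduct (k = 15.0 /M/h)
    reagent + bis adduct → tris adduct (k = 19.0 /M/h)
    starting material + reagent → single product (k = 7.70 /M/h)

**Neighbouring flask.** In the flask, tris adduct at 21.3% lies below the filling number of 26.7% and inside my range. Reagent is the limiting reagent in the flask, with 0% of its charge left against 28% of starting material. The neighbouring flask holds 0.072 M starting material and the same reagent, so its filling number is 66.7%. The same reckoning, with the same late reading, gives it tris adduct between 60.2% and 64.5%. Its tris adduct stands at 58.5%, below that range, with 10.8% single product and 6.86% bis adduct.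

Readings and results come from a simulation with constants of no real substance, noise included.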